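The route rests on cutting the γ-lactone (oxolan-2-one ring) at C3–C4 and at the O1–C2 acyl bond. Dimethyl malonate opens a 2,2-disubstituted epoxide at its CH2 and the freed tertiary alkoxide acylates in the same operation. Ring O1 and the methyl-bearing quaternary C5 therefore come from the epoxide, C4 from its CH2, and the erythro C5/C1′ pair is carried over untouched from a Sharpless kinetic-resolution epoxidation. The precursor is the silyl ether of a vinyl epoxy carbinol. After decarboxylation its vinyl group is hydroborated and joined by B-alkyl Suzuki coupling to an (E)-iodoalkene whose C–OMe centre comes from a glycolate Ireland–Claisen rearrangement.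

Key step: step 4

Step 1
Reactants: 1 methacrolein; 2 vinylmagnesium bromide
Product: 3 rac-2-methylpenta-1,4-dien-3-ol
Conditions: THF, −78 → 0 °C; aqueous work-up
Reagents that add atoms: none
Why: Grignard 1,2-addition of the vinyl nucleophile to the aldehyde of the enal should give the racemic divinyl carbinol, whose single stereocentre is resolved in step 2.

Step 2
Reactants: 3 rac-2-methylpenta-1,4-dien-3-ol
Product: 4 (1R)-1-[(2S)-2-methyloxiran-2-yl]prop-2-en-1-ol
Conditions: Ti(OiPr)4, D-(−)-diisopropyl tartrate, tBuOOH (about 0.5 equiv), 4 Å molecular sieves, CH2Cl2, −20 °C; non-aqueous work-up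
Reagents that add atoms: tert-butyl hydroperoxide, CC(C)(C)OO
Why: Sharpless kinetic-resolution epoxidation: with the D-(−)-tartrate the (R)-enantiomer should be epoxidised fast at its more electron-rich 1,1-disubstituted olefin with the erythro preference of the titanium–tartrate system, which sets C1 (R) and C2′ (S) under reagent control, while the (S)-enantiomer is matched only at its slower vinyl group and gives a separable regioisomer.

Step 3
Reactants: 4 (1R)-1-[(2S)-2-methyloxiran-2-yl]prop-2-en-1-ol
Product: 5 tert-butyl(dimethyl){[(1R)-1-[(2S)-2-methyloxiran-2-yl]prop-2-en-1-yl]oxy}silane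
Conditions: TBSCl, imidazole, DMF, rt
Reagents that add atoms: tert-butyldimethylsilyl chloride, CC(C)(C)[Si](C)(C)Cl
Why: Silyl ether formation under the mild imidazole conditions should cap the secondary hydroxyl without touching the acid-sensitive epoxide, so that only one alkoxide can form in step 4.

Step 4
Reactants: 5 tert-butyl(dimethyl){[(1R)-1-[(2S)-2-methyloxiran-2-yl]prop-2-en-1-yl]oxy}silane; 6 dimethyl malonate
Product: 8 methyl (5S)-5-[(1R)-1-(tert-butyldimethylsilyloxy)prop-2-en-1-yl]-5-methyl-2-oxooxolane-3-carboxylate (both C3 epimers), via sodium alkoxide of the ring-opened malonate 7 (not isolated)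
Conditions: NaOMe, MeOH, reflux (6 in slight excess over the base); AcOH quench
Reagents that add atoms: none
Why: The sodium enolate of 6 attacks the unsubstituted epoxide carbon in an SN2 opening, and the tertiary alkoxide 7 that is set free adds to one of the two ester carbonyls and expels methoxide. The closest known reaction type is the base-mediated opening of terminal 2,2-disubstituted epoxides by malonate with lactonisation in the same flask. The oxolan-2-one ring closes by 5-exo-trig acyl substitution at the ester carbonyl. The only new stereocentre, the ester-bearing C3, is not controlled and need not be, because step 5 removes it; C5 and C1′ are untouched, since the C5–O bond of the epoxide is never broken. The step needs attack at CH2 and not at the quaternary carbon, which the full substitution of that carbon and the SN2 character of the opening secure, and it needs the tertiary alkoxide to acylate and not to take the silyl group, which the congestion of a tertiary silyl ether and the fast five-ring closure in a protic medium should secure.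

Step 5
Reactants: 8 methyl (5S)-5-[(1R)-1-(tert-butyldimethylsilyloxy)prop-2-en-1-yl]-5-methyl-2-oxooxolane-3-carboxylate
Product: 9 (5S)-5-[(1R)-1-(tert-butyldimethylsilyloxy)prop-2-en-1-yl]-5-methyloxolan-2-one
Conditions: LiCl, H2O, DMSO, 150 °C
Reagents that add atoms: none
Why: Krapcho dealkoxycarbonylation: chloride should demethylate the activated ester and the carboxylate so formed loses CO2, which removes the uncontrolled C3 centre and leaves the lactone, the vinyl group and the silyl ether intact.

Step 6
Reactants: 10 furan-3-carbaldehyde; 11 (triphenylphosphoranylidene)acetaldehyde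
Product: 12 (2E)-3-(furan-3-yl)prop-2-enal
Conditions: toluene, 80 °C
Reagents that add atoms: none
Why: Wittig olefination with the stabilised formyl ylide should give the (E)-enal by two-carbon homologation of the aldehyde.

Step 7
Reactants: 12 (2E)-3-(furan-3-yl)prop-2-enal
Product: 13 3-(furan-3-yl)propanal
Conditions: Hantzsch ester (diethyl 2,6-dimethyl-1,4-dihydropyridine-3,5-dicarboxylate), dibenzylammonium trifluoroacetate (cat.), THF, rt
Reagents that add atoms: none
Why: Iminium-catalysed transfer hydrogenation from the Hantzsch ester should reduce only the conjugated C=C bond and leave the aldehyde and the furan untouched.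

Step 8
Reactants: 13 3-(furan-3-yl)propanal; 14 isopropenylmagnesium bromide
Product: 15 rac-5-(furan-3-yl)-2-methylpent-1-en-3-ol
Conditions: THF, −78 → 0 °C; aqueous work-up
Reagents that add atoms: none
Why: Grignard 1,2-addition to the aldehyde should give the racemic 2-methylallylic alcohol needed for the resolution of step 9.

Step 9
Reactants: 15 rac-5-(furan-3-yl)-2-methylpent-1-en-3-ol
Product: 16 (3S)-5-(furan-3-yl)-2-methylpent-1-en-3-ol (recovered enantiomer)
Conditions: Ti(OiPr)4, D-(−)-diisopropyl tartrate, tBuOOH (0.6 equiv), 4 Å molecular sieves, CH2Cl2, −20 °C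
Reagents that add atoms: none
Why: Sharpless kinetic resolution: with the D-(−)-tartrate the (R)-enantiomer should be epoxidised much faster than the (S)-enantiomer, which is recovered in high enantiomeric purity once slightly more than half of the alcohol has reacted.

Step 10
Reactants: 16 (3S)-5-(furan-3-yl)-2-methylpent-1-en-3-ol; 17 methoxyacetyl chloride
Product: 18 (3S)-5-(furan-3-yl)-2-methylpent-1-en-3-yl methoxyacetate
Conditions: pyridine, DMAP (cat.), CH2Cl2, 0 °C
Reagents that add atoms: none
Why: DMAP-catalysed acylation of the secondary alcohol by the acid chloride should proceed with retention, since the C–O bond of the carbinol is not broken.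

Step 11
Reactants: 18 (3S)-5-(furan-3-yl)-2-methylpent-1-en-3-yl methoxyacetate
Product: 21 (2S,4E)-7-(furan-3-yl)-2-methoxy-4-methylhept-4-en-1-ol, via (Z)-silyl ketene acetal 19 (not isolated), via trimethylsilyl ester of the rearranged acid 20 (not isolated)
Conditions: LiN(SiMe3)2, Me3SiCl, THF, −78 °C → rt; then LiAlH4, 0 °C
Reagents that add atoms: none
Why: Ireland–Claisen rearrangement of a glycolate ester: the lithium-chelated enolate is trapped as the (Z)-silyl ketene acetal 19, which should rearrange through a chair with the furylethyl chain equatorial, so that the (S)-carbinol configuration is transferred to the new (S)-C–OMe centre and the trisubstituted olefin forms as the (E)-isomer, and LiAlH4 then reduces the silyl ester 20 in the same flask.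

Step 12
Reactants: 21 (2S,4E)-7-(furan-3-yl)-2-methoxy-4-methylhept-4-en-1-ol
Product: 22 (2S,4E)-7-(furan-3-yl)-2-methoxy-4-methylhept-4-enal
Conditions: Dess–Martin periodinane, pyridine, CH2Cl2, 0 °C → rt; used at once
Reagents that add atoms: none
Why: Dess–Martin oxidation under buffered conditions should stop at the α-methoxy aldehyde without epimerising it and without harming the furan.

Step 13
Reactants: 22 (2S,4E)-7-(furan-3-yl)-2-methoxy-4-methylhept-4-enal
Product: 23 3-[(3E,6S)-8,8-dibromo-6-methoxy-4-methylocta-3,7-dien-1-yl]furan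
Conditions: CBr4, PPh3, Et3N, CH2Cl2, 0 °C (aldehyde added to the preformed ylide)
Reagents that add atoms: carbon tetrabromide, BrC(Br)(Br)Br
Why: Corey–Fuchs dibromo-olefination with the preformed phosphorus ylide should convert the aldehyde without a base strong enough to epimerise the α-methoxy centre.

Step 14
Reactants: 23 3-[(3E,6S)-8,8-dibromo-6-methoxy-4-methylocta-3,7-dien-1-yl]furan
Product: 25 3-[(3E,6S)-6-methoxy-4-methylnon-3-en-7-yn-1-yl]furan, via lithium acetylide 24 (not isolated)
Conditions: n-BuLi (2 equiv), THF, −78 °C; then MeI, −78 °C → rt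
Reagents that add atoms: iodomethane, CI
Why: Corey–Fuchs alkyne formation: bromine–lithium exchange, 1,2-shift and deprotonation should give the lithium acetylide 24, which is C-methylated by MeI in the same flask at a temperature where the furan is not lithiated.

Step 15
Reactants: 25 3-[(3E,6S)-6-methoxy-4-methylnon-3-en-7-yn-1-yl]furan
Product: 27 3-[(3E,6S,7E)-8-iodo-6-methoxy-4-methylnona-3,7-dien-1-yl]furan, via alkenylzirconocene chloride 26 (not isolated)
Conditions: Cp2Zr(H)Cl (excess), THF, rt → 40 °C; then I2, 0 °C
Reagents that add atoms: iodine, II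
Why: Hydrozirconation–iodination: syn addition of Zr–H should place zirconium on the methyl-bearing alkyne carbon, remote from the branched C–OMe carbon, and iodinolysis with retention then gives the (E)-iodoalkene.

Step 16
Reactants: 9 (5S)-5-[(1R)-1-(tert-butyldimethylsilyloxy)prop-2-en-1-yl]-5-methyloxolan-2-one; 27 3-[(3E,6S,7E)-8-iodo-6-methoxy-4-methylnona-3,7-dien-1-yl]furan
Product: 29 (5S)-5-[(1R,4E,6S,8E)-1-(tert-butyldimethylsilyloxy)-11-(furan-3-yl)-6-methoxy-4,8-dimethylundeca-4,8-dien-1-yl]-5-methyloxolan-2-one, via B-alkyl-9-borabicyclononane 28 (not isolated)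
Conditions: 9-BBN, THF, rt; then 27, Pd(dppf)Cl2 (cat.), AsPh3, Cs2CO3, DMF–H2O, rt
Reagents that add atoms: none
Why: Hydroboration followed by B-alkyl Suzuki–Miyaura coupling: 9-BBN should add anti-Markovnikov to the terminal vinyl group and the alkylborane 28 should couple with the iodoalkene with retention of its (E)-geometry, the protected lactone and the furan being inert to the borane and to the mild base.

Step 17
Reactants: 29 (5S)-5-[(1R,4E,6S,8E)-1-(tert-butyldimethylsilyloxy)-11-(furan-3-yl)-6-methoxy-4,8-dimethylundeca-4,8-dien-1-yl]-5-methyloxolan-2-one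
Product: 30 (5S)-5-[(1R,4E,6S,8E)-11-(furan-3-yl)-1-hydroxy-6-methoxy-4,8-dimethylundeca-4,8-dien-1-yl]-5-methyloxolan-2-one (CNP0306177.2)
Conditions: Bu4NF, AcOH, THF, rt
Reagents that add atoms: none
Why: Fluoride-mediated desilylation buffered with AcOH should free the C1′ hydroxyl without leaving a basic alkoxide beside the lactone and without acid that could ionise the allylic methyl ether or harm the furan.

Compound list
1 | methacrolein | C=C(C)C=O | starting material
2 | vinylmagnesium bromide | C=C[Mg]Br | starting material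
3 | rac-2-methylpenta-1,4-dien-3-ol | C=CC(O)C(C)=C | intermediate
4 | (1R)-1-[(2S)-2-methyloxiran-2-yl]prop-2-en-1-ol | C=C[C@@H](O)[C@]1(C)CO1 | intermediate
5 | tert-butyl(dimethyl){[(1R)-1-[(2S)-2-methyloxiran-2-yl]prop-2-en-1-yl]oxy}silane | C=C[C@@H](O[Si](C)(C)C(C)(C)C)[C@]1(C)CO1 | intermediate
6 | dimethyl malonate | COC(=O)CC(=O)OC | starting material
7 | sodium alkoxide of dimethyl 2-[(2S,3R)-3-(tert-butyldimethylsilyloxy)-2-hydroxy-2-methylpent-4-en-1-yl]propanedioate | C=C[C@@H](O[Si](C)(C)C(C)(C)C)[C@]([O-])(C)CC(C(=O)OC)C(=O)OC.[Na+] | intermediate (not isolated)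
8 | methyl (5S)-5-[(1R)-1-(tert-butyldimethylsilyloxy)prop-2-en-1-yl]-5-methyl-2-oxooxolane-3-carboxylate, both C3 epimers | C=C[C@@H](O[Si](C)(C)C(C)(C)C)[C@]1(C)CC(C(=O)OC)C(=O)O1 | intermediate
9 | (5S)-5-[(1R)-1-(tert-butyldimethylsilyloxy)prop-2-en-1-yl]-5-methyloxolan-2-one | C=C[C@@H](O[Si](C)(C)C(C)(C)C)[C@]1(C)CCC(=O)O1 | intermediate
10 | furan-3-carbaldehyde | O=Cc1ccoc1 | starting material
11 | (triphenylphosphoranylidene)acetaldehyde | O=CC=P(c1ccccc1)(c1ccccc1)c1ccccc1 | starting material
12 | (2E)-3-(furan-3-yl)prop-2-enal | O=C/C=C/c1ccoc1 | intermediate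
13 | 3-(furan-3-yl)propanal | O=CCCc1ccoc1 | intermediate
14 | isopropenylmagnesium bromide (prop-1-en-2-ylmagnesium bromide) | C=C(C)[Mg]Br | starting material
15 | rac-5-(furan-3-yl)-2-methylpent-1-en-3-ol | C=C(C)C(O)CCc1ccoc1 | intermediate
16 | (3S)-5-(furan-3-yl)-2-methylpent-1-en-3-ol | C=C(C)[C@@H](O)CCc1ccoc1 | intermediate
17 | methoxyacetyl chloride | COCC(=O)Cl | starting material
18 | (3S)-5-(furan-3-yl)-2-methylpent-1-en-3-yl methoxyacetate | C=C(C)[C@@H](OC(=O)COC)CCc1ccoc1 | intermediate
19 | [(1Z)-1-{[(3S)-5-(furan-3-yl)-2-methylpent-1-en-3-yl]oxy}-2-methoxyethenyl]oxy(trimethyl)silane, OMe cis to OSiMe3 | C=C(C)[C@@H](O/C(O[Si](C)(C)C)=C/OC)CCc1ccoc1 | intermediate (not isolated)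
20 | trimethylsilyl (2S,4E)-7-(furan-3-yl)-2-methoxy-4-methylhept-4-enoate | CO[C@H](C(=O)O[Si](C)(C)C)C/C(C)=C/CCc1ccoc1 | intermediate (not isolated)
21 | (2S,4E)-7-(furan-3-yl)-2-methoxy-4-methylhept-4-en-1-ol | CO[C@H](CO)C/C(C)=C/CCc1ccoc1 | intermediate
22 | (2S,4E)-7-(furan-3-yl)-2-methoxy-4-methylhept-4-enal | CO[C@H](C=O)C/C(C)=C/CCc1ccoc1 | intermediate
23 | 3-[(3E,6S)-8,8-dibromo-6-methoxy-4-methylocta-3,7-dien-1-yl]furan | CO[C@H](C=C(Br)Br)C/C(C)=C/CCc1ccoc1 | intermediate
24 | lithium (3S,5E)-8-(furan-3-yl)-3-methoxy-5-methyloct-5-en-1-yn-1-ide | CO[C@H](C#C[Li])C/C(C)=C/CCc1ccoc1 | intermediate (not isolated)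
25 | 3-[(3E,6S)-6-methoxy-4-methylnon-3-en-7-yn-1-yl]furan | CO[C@H](C#CC)C/C(C)=C/CCc1ccoc1 | intermediate
26 | chlorobis(cyclopentadienyl)[(2E,4S,6E)-9-(furan-3-yl)-4-methoxy-6-methylnona-2,6-dien-2-yl]zirconium | CO[C@H](/C=C(\C)[Zr](Cl)(C1C=CC=C1)C1C=CC=C1)C/C(C)=C/CCc1ccoc1 | intermediate (not isolated)
27 | 3-[(3E,6S,7E)-8-iodo-6-methoxy-4-methylnona-3,7-dien-1-yl]furan | CO[C@H](/C=C(\C)I)C/C(C)=C/CCc1ccoc1 | intermediate
28 | (5S)-5-[(1R)-3-(9-borabicyclo[3.3.1]nonan-9-yl)-1-(tert-butyldimethylsilyloxy)propyl]-5-methyloxolan-2-one | CC(C)(C)[Si](C)(C)O[C@H](CCB1C2CCCC1CCC2)[C@]1(C)CCC(=O)O1 | intermediate (not isolated)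
29 | (5S)-5-[(1R,4E,6S,8E)-1-(tert-butyldimethylsilyloxy)-11-(furan-3-yl)-6-methoxy-4,8-dimethylundeca-4,8-dien-1-yl]-5-methyloxolan-2-one | CO[C@H](/C=C(\C)CC[C@@H](O[Si](C)(C)C(C)(C)C)[C@]1(C)CCC(=O)O1)C/C(C)=C/CCc1ccoc1 | intermediate
30 | (5S)-5-[(1R,4E,6S,8E)-11-(furan-3-yl)-1-hydroxy-6-methoxy-4,8-dimethylundeca-4,8-dien-1-yl]-5-methyloxolan-2-one | CO[C@H](/C=C(\C)CC[C@@H](O)[C@]1(C)CCC(=O)O1)C/C(C)=C/CCc1ccoc1 | target

Total step count: 17, with the one-flask sequences of steps 4, 11, 14, 15 and 16 counted as one step each.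
Longest linear sequence: 12 steps (steps 6–17, from furan-3-carbaldehyde); the lactone branch needs steps 1–5 before the union in step 16.

Steps most likely to fail

Step 4 (key step). The SN2 opening at the CH2 next to the quaternary carbon may be slow. That would leave time for solvolysis of the epoxide or for transfer of the silyl group to the tertiary alkoxide before the five-ring closure. Fallback: setting out from 5, lithiated acetonitrile (LiCH2CN from MeCN and n-BuLi, THF, −78 °C → rt), a smaller and more reactive two-carbon nucleophile, would open the epoxide at CH2 to give (4S,5R)-5-(tert-butyldimethylsilyloxy)-4-hydroxy-4-methylhept-6-enenitrile F1. Hydrolysis of the nitrile (KOH, aqueous EtOH, reflux) would give (4S,5R)-5-(tert-butyldimethylsilyloxy)-4-hydroxy-4-methylhept-6-enoic acid F2 as its salt. Mild acidification would then lactonise F2 to 9, so that the route is rejoined after step 5 and no decarboxylation is needed.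

Step 2. Discrimination between the two allylic olefins and between the two enantiomers may be incomplete, which would erode regio- and enantiopurity, and the small, volatile, water-soluble epoxy alcohol may be lost on isolation. Fallback: setting out from 1, ethynylmagnesium bromide would give rac-2-methylpent-1-en-4-yn-3-ol F3, in which the isopropenyl group is the only olefin. The same D-(−)-tartrate-controlled kinetic-resolution epoxidation would then give (1R)-1-[(2S)-2-methyloxiran-2-yl]prop-2-yn-1-ol F4. Semihydrogenation of the alkyne (H2, Pd on CaCO3 poisoned with Pb(OAc)2, quinoline) would return to 4.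

Step 17. Cleavage of the hindered silyl ether may be sluggish, and once the hydroxyl is free under fluoride the acyl group may migrate from the tertiary to the secondary oxygen, expanding the lactone ring. Fallback: setting out from 9, the silyl ether would be cleaved first (Bu4NF, AcOH, THF) on the small vinyl lactone to give (5S)-5-[(1R)-1-hydroxyprop-2-en-1-yl]-5-methyloxolan-2-one F5. Hydroboration with an excess of 9-BBN, which also borylates the hydroxyl with loss of hydrogen, would give (5S)-5-[(1R)-3-(9-borabicyclo[3.3.1]nonan-9-yl)-1-(9-borabicyclo[3.3.1]nonan-9-yloxy)propyl]-5-methyloxolan-2-one F6. Coupling of F6 with 27 under the conditions of step 16 would deliver 30 directly, so that the finished molecule never meets a deprotection.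

Further compounds
F1 | step 4 | (4S,5R)-5-(tert-butyldimethylsilyloxy)-4-hydroxy-4-methylhept-6-enenitrile | C=C[C@@H](O[Si](C)(C)C(C)(C)C)[C@](O)(C)CCC#N
F2 | step 4 | (4S,5R)-5-(tert-butyldimethylsilyloxy)-4-hydroxy-4-methylhept-6-enoic acid | C=C[C@@H](O[Si](C)(C)C(C)(C)C)[C@](O)(C)CCC(=O)O
F3 | step 2 | rac-2-methylpent-1-en-4-yn-3-ol | C#CC(O)C(C)=C
F4 | step 2 | (1R)-1-[(2S)-2-methyloxiran-2-yl]prop-2-yn-1-ol | C#C[C@@H](O)[C@]1(C)CO1
F5 | step 17 | (5S)-5-[(1R)-1-hydroxyprop-2-en-1-yl]-5-methyloxolan-2-one | C=C[C@@H](O)[C@]1(C)CCC(=O)O1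
F6 | step 17 | (5S)-5-[(1R)-3-(9-borabicyclo[3.3.1]nonan-9-yl)-1-(9-borabicyclo[3.3.1]nonan-9-yloxy)propyl]-5-methyloxolan-2-one | C1CCC2CCCC1B2O[C@H](CCB1C2CCCC1CCC2)[C@]1(C)CCC(=O)O1
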